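## Retrosynthetic overview

1. The target comes from its bis-TBS ether by a final fluoride desilylation; the E-arylidene C=C comes from a β-acetoxy lactone by E1cB elimination.
2. Key C–C bond (lactone C3 to the benzylic carbon): intermolecular aldol addition of the lithium enolate of (R)-4-(4-TBSO-3-methoxybenzyl)butyrolactone to O-TBS-syringaldehyde.
3. The lactone is the only ring that is built, and it is closed before the aldol; it comes from a γ-hydroxy tert-butyl ester obtained by reductive removal of an Evans auxiliary.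
4. The C4 stereocentre comes from Evans alkylation of the N-(3-arylpropanoyl)-(S)-4-benzyloxazolidinone with tert-butyl bromoacetate.
5. Building blocks: ferulic acid, (S)-4-benzyl-2-oxazolidinone, tert-butyl bromoacetate and syringaldehyde; both aromatic rings are bought.

Assumption: compound numbers follow the forward route; TBS = tert-butyldimethylsilyl; NaHMDS, LDA, LiBH4 and TBAF are used as purchased solutions.

## Route

Step 1
Reactants: 1 (E)-ferulic acid
Product: 2 3-(4-hydroxy-3-methoxyphenyl)propanoic acid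
Conditions: H2 (1 atm), 10% Pd/C, EtOH, rt
Reagents that add atoms: none
Why: Catalytic hydrogenation saturates the conjugated alkene cleanly, while the arene, phenol and acid are inert at 1 atm.

Step 2
Reactants: 2 3-(4-hydroxy-3-methoxyphenyl)propanoic acid
Product: 4 3-(4-TBSO-3-methoxyphenyl)propanoic acid, via bis-silylated ester 3 (not isolated)
Conditions: TBSCl (2.5 equiv), imidazole (5 equiv), DMF, rt; then AcOH/THF/H2O (3:1:1), rt
Reagents that add atoms: tert-butyldimethylsilyl chloride, CC(C)(C)[Si](C)(C)Cl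
Why: Silylation caps both phenol and acid, and the far more labile silyl ester is then hydrolysed selectively in aqueous acetic acid, which aryl TBS ethers tolerate.

Step 3
Reactants: 4 3-(4-TBSO-3-methoxyphenyl)propanoic acid; 5 (S)-4-benzyl-2-oxazolidinone
Product: 7 (S)-4-benzyl-3-[3-(4-TBSO-3-methoxyphenyl)propanoyl]oxazolidin-2-one, via mixed pivalic anhydride 6 (not isolated)
Conditions: PivCl (1.1 equiv), Et3N (2.5 equiv), THF, −20 °C; then 5, LiCl (1.1 equiv), −20 °C → rt
Reagents that add atoms: none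
Why: N-acylation of the oxazolidinone through the mixed anhydride goes at the unhindered acyl carbon, because the pivaloyl carbonyl is sterically shielded.

Step 4
Reactants: 7 (S)-4-benzyl-3-[3-(4-TBSO-3-methoxyphenyl)propanoyl]oxazolidin-2-one; 8 tert-butyl bromoacetate
Product: 10 tert-butyl (R)-4-[(S)-4-benzyl-2-oxooxazolidin-3-yl]-3-(4-TBSO-3-methoxybenzyl)-4-oxobutanoate, via sodium Z-enolate 9 (not isolated)
Conditions: NaHMDS (1.1 equiv), THF, −78 °C; then 8 (2 equiv), −78 → −40 °C; aq NH4Cl
Reagents that add atoms: none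
Why: Evans asymmetric alkylation: the chelated sodium Z-enolate is alkylated on the face opposite the auxiliary benzyl group, which sets the new stereocentre as R (dr typically ≥ 95:5, minor diastereomer removed by chromatography).

Step 5
Reactants: 10 tert-butyl (R)-4-[(S)-4-benzyl-2-oxooxazolidin-3-yl]-3-(4-TBSO-3-methoxybenzyl)-4-oxobutanoate
Product: 11 tert-butyl (R)-3-(hydroxymethyl)-4-(4-TBSO-3-methoxyphenyl)butanoate
Conditions: LiBH4 (2 equiv), MeOH (2 equiv), THF, 0 °C; aq NH4Cl
Reagents that add atoms: none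
Why: Reductive cleavage of the Evans auxiliary: LiBH4 reduces the activated exocyclic imide carbonyl much faster than the hindered tert-butyl ester, and the stereocentre is not touched (auxiliary 5 is recovered).

Step 6
Reactants: 11 tert-butyl (R)-3-(hydroxymethyl)-4-(4-TBSO-3-methoxyphenyl)butanoate
Product: 12 (R)-4-(4-TBSO-3-methoxybenzyl)dihydrofuran-2(3H)-one
Conditions: p-TsOH·H2O (0.1 equiv), toluene, 80 °C
Reagents that add atoms: none
Why: Acid-catalysed lactonisation: the tert-butyl ester is cleaved with loss of isobutene and the γ-hydroxy acid closes to the five-membered lactone, with the aryl silyl ether stable to catalytic acid.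

Step 7
Reactants: 13 syringaldehyde
Product: 14 4-TBSO-3,5-dimethoxybenzaldehyde
Conditions: TBSCl (1.3 equiv), imidazole (2.5 equiv), DMAP (cat.), DMF, rt → 40 °C
Reagents that add atoms: tert-butyldimethylsilyl chloride, CC(C)(C)[Si](C)(C)Cl
Why: Silylation of the phenol removes the acidic proton that would quench the enolate in the aldol step.

Step 8
Reactants: 12 (R)-4-(4-TBSO-3-methoxybenzyl)dihydrofuran-2(3H)-one; 14 4-TBSO-3,5-dimethoxybenzaldehyde
Product: 16 (3S,4R)-3-[(4-TBSO-3,5-dimethoxyphenyl)(hydroxy)methyl]-4-(4-TBSO-3-methoxybenzyl)dihydrofuran-2(3H)-one (both carbinol epimers), via lithium lactone enolate 15 (not isolated)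
Conditions: LDA (1.15 equiv), THF, −78 °C, 45 min; then 14 (1.2 equiv), −78 °C, 1 h; AcOH quench at −78 °C
Reagents that add atoms: none
Why: Directed aldol addition of the preformed lithium lactone enolate to the non-enolisable aldehyde forms the key C–C bond anti to the C4 benzyl group (3,4-trans); the C3 and carbinol centres are removed later, so their ratio does not matter.

Step 9
Reactants: 16 (3S,4R)-3-[(4-TBSO-3,5-dimethoxyphenyl)(hydroxy)methyl]-4-(4-TBSO-3-methoxybenzyl)dihydrofuran-2(3H)-one (both carbinol epimers)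
Product: 17 (4-TBSO-3,5-dimethoxyphenyl)[(3S,4R)-4-(4-TBSO-3-methoxybenzyl)-2-oxotetrahydrofuran-3-yl]methyl acetate (both epimers)
Conditions: Ac2O (3 equiv), Et3N (4 equiv), DMAP (0.1 equiv), CH2Cl2, 0 °C → rt
Reagents that add atoms: acetic anhydride, CC(=O)OC(C)=O
Why: DMAP-catalysed acetylation turns the hydroxyl into a leaving group under basic conditions, so no benzylic cation forms that could undergo Friedel–Crafts closure onto the other ring.

Step 10
Reactants: 17 (4-TBSO-3,5-dimethoxyphenyl)[(3S,4R)-4-(4-TBSO-3-methoxybenzyl)-2-oxotetrahydrofuran-3-yl]methyl acetate (both epimers)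
Product: 18 (3E,4R)-3-(4-TBSO-3,5-dimethoxybenzylidene)-4-(4-TBSO-3-methoxybenzyl)dihydrofuran-2(3H)-one
Conditions: DBU (1.5 equiv), toluene, 0 °C → rt
Reagents that add atoms: none
Why: E1cB elimination of acetate through the lactone enolate converges both epimers to the thermodynamically preferred E alkene (aryl trans to the carbonyl), and C4–H is not removed under these mild conditions.

Step 11
Reactants: 18 (3E,4R)-3-(4-TBSO-3,5-dimethoxybenzylidene)-4-(4-TBSO-3-methoxybenzyl)dihydrofuran-2(3H)-one
Product: 19 (3E,4R)-3-(4-hydroxy-3,5-dimethoxybenzylidene)-4-(4-hydroxy-3-methoxybenzyl)dihydrofuran-2(3H)-one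
Conditions: TBAF (2.4 equiv), AcOH (2.4 equiv), THF, 0 °C
Reagents that add atoms: none
Why: Fluoride-mediated desilylation frees both phenols, and the acetic acid buffer keeps the medium non-basic so the alkene geometry, the lactone and the C4 centre are preserved.

## Compound list

1 | (E)-ferulic acid | COc1cc(/C=C/C(=O)O)ccc1O | starting material
2 | 3-(4-hydroxy-3-methoxyphenyl)propanoic acid | COc1cc(CCC(=O)O)ccc1O | intermediate
3 | tert-butyldimethylsilyl 3-[4-(tert-butyldimethylsilyloxy)-3-methoxyphenyl]propanoate (not isolated) | COc1cc(CCC(=O)O[Si](C)(C)C(C)(C)C)ccc1O[Si](C)(C)C(C)(C)C | intermediate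
4 | 3-[4-(tert-butyldimethylsilyloxy)-3-methoxyphenyl]propanoic acid | COc1cc(CCC(=O)O)ccc1O[Si](C)(C)C(C)(C)C | intermediate
5 | (S)-4-benzyl-2-oxazolidinone | O=C1N[C@@H](Cc2ccccc2)CO1 | starting material
6 | 3-[4-(tert-butyldimethylsilyloxy)-3-methoxyphenyl]propanoic pivalic anhydride (not isolated) | COc1cc(CCC(=O)OC(=O)C(C)(C)C)ccc1O[Si](C)(C)C(C)(C)C | intermediate
7 | (S)-4-benzyl-3-{3-[4-(tert-butyldimethylsilyloxy)-3-methoxyphenyl]propanoyl}oxazolidin-2-one | COc1cc(CCC(=O)N2C(=O)OC[C@@H]2Cc2ccccc2)ccc1O[Si](C)(C)C(C)(C)C | intermediate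
8 | tert-butyl bromoacetate | CC(C)(C)OC(=O)CBr | starting material
9 | sodium (Z)-enolate of 7 (not isolated) | [Na+].[O-]/C(=C\Cc1ccc(O[Si](C)(C)C(C)(C)C)c(OC)c1)N1C(=O)OC[C@@H]1Cc1ccccc1 | intermediate
10 | tert-butyl (R)-4-[(S)-4-benzyl-2-oxooxazolidin-3-yl]-3-[4-(tert-butyldimethylsilyloxy)-3-methoxybenzyl]-4-oxobutanoate | COc1cc(C[C@H](CC(=O)OC(C)(C)C)C(=O)N2C(=O)OC[C@@H]2Cc2ccccc2)ccc1O[Si](C)(C)C(C)(C)C | intermediate
11 | tert-butyl (R)-4-[4-(tert-butyldimethylsilyloxy)-3-methoxyphenyl]-3-(hydroxymethyl)butanoate | COc1cc(C[C@H](CC(=O)OC(C)(C)C)CO)ccc1O[Si](C)(C)C(C)(C)C | intermediate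
12 | (R)-4-[4-(tert-butyldimethylsilyloxy)-3-methoxybenzyl]dihydrofuran-2(3H)-one | COc1cc(C[C@H]2COC(=O)C2)ccc1O[Si](C)(C)C(C)(C)C | intermediate
13 | syringaldehyde (4-hydroxy-3,5-dimethoxybenzaldehyde) | COc1cc(C=O)cc(OC)c1O | starting material
14 | 4-(tert-butyldimethylsilyloxy)-3,5-dimethoxybenzaldehyde | COc1cc(C=O)cc(OC)c1O[Si](C)(C)C(C)(C)C | intermediate
15 | lithium enolate of 12, lithium (R)-4-[4-(tert-butyldimethylsilyloxy)-3-methoxybenzyl]-4,5-dihydrofuran-2-olate (not isolated) | [Li+].[O-]C1=C[C@@H](Cc2ccc(O[Si](C)(C)C(C)(C)C)c(OC)c2)CO1 | intermediate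
16 | (3S,4R)-3-{[4-(tert-butyldimethylsilyloxy)-3,5-dimethoxyphenyl](hydroxy)methyl}-4-[4-(tert-butyldimethylsilyloxy)-3-methoxybenzyl]dihydrofuran-2(3H)-one, both epimers at the carbinol carbon | COc1cc(C[C@H]2COC(=O)[C@@H]2C(O)c2cc(OC)c(O[Si](C)(C)C(C)(C)C)c(OC)c2)ccc1O[Si](C)(C)C(C)(C)C | intermediate
17 | [4-(tert-butyldimethylsilyloxy)-3,5-dimethoxyphenyl]{(3S,4R)-4-[4-(tert-butyldimethylsilyloxy)-3-methoxybenzyl]-2-oxotetrahydrofuran-3-yl}methyl acetate, both epimers at the acetoxy carbon | COc1cc(C[C@H]2COC(=O)[C@@H]2C(OC(C)=O)c2cc(OC)c(O[Si](C)(C)C(C)(C)C)c(OC)c2)ccc1O[Si](C)(C)C(C)(C)C | intermediate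
18 | (3E,4R)-3-[4-(tert-butyldimethylsilyloxy)-3,5-dimethoxybenzylidene]-4-[4-(tert-butyldimethylsilyloxy)-3-methoxybenzyl]dihydrofuran-2(3H)-one | COc1cc(C[C@H]2COC(=O)/C2=C/c2cc(OC)c(O[Si](C)(C)C(C)(C)C)c(OC)c2)ccc1O[Si](C)(C)C(C)(C)C | intermediate
19 | (3E,4R)-3-(4-hydroxy-3,5-dimethoxybenzylidene)-4-(4-hydroxy-3-methoxybenzyl)dihydrofuran-2(3H)-one (CNP0351244.1) | COc1cc(C[C@H]2COC(=O)/C2=C/c2cc(OC)c(O)c(OC)c2)ccc1O | target

## Summary

Total step count: 11.
Longest linear sequence: 10 steps (steps 1–6 and 8–11, from ferulic acid); step 7 is a one-step side branch.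

Steps most likely to fail:

Step 8 (aldol addition). The electron-rich aldehyde is a modest electrophile and the lithium aldolate can revert on warming, so conversion may be low. The fallback sets out from 12 and replaces the reversible addition by an acylation followed by reduction. Claisen-type C-acylation of the lithium enolate of 12 (LiHMDS 2.2 equiv, THF, −78 → 0 °C) with methyl 4-(tert-butyldimethylsilyloxy)-3,5-dimethoxybenzoate F2 (made from commercial methyl syringate with TBSCl and imidazole in DMF) gives the β-keto lactone (3S,4R)-3-[4-(tert-butyldimethylsilyloxy)-3,5-dimethoxybenzoyl]-4-[4-(tert-butyldimethylsilyloxy)-3-methoxybenzyl]dihydrofuran-2(3H)-one F3. This acylation is driven forward by deprotonation of the product and cannot undergo retro-aldol. Reduction of the ketone with NaBH4 (MeOH/THF, −20 °C) then comes back to the route at 16.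

Step 10 (E-selective elimination). The risks are an E/Z mixture, base-induced migration of the double bond into the ring with loss of the C4 stereocentre, and partial silyl loss. The fallback sets out from 16 (skipping 17) and separates alkene formation from control of geometry. Neutral dehydration with Martin sulfurane (CH2Cl2, 0 °C) gives 18 together with its geometric isomer (3Z,4R)-3-[4-(tert-butyldimethylsilyloxy)-3,5-dimethoxybenzylidene]-4-[4-(tert-butyldimethylsilyloxy)-3-methoxybenzyl]dihydrofuran-2(3H)-one F4. The mixture is then equilibrated with catalytic iodine (CH2Cl2, ambient light) to the more stable E isomer, which comes back to the route at 18.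

Step 5 (reductive removal of the auxiliary). The risks are over-reduction of the tert-butyl ester to the diol and endocyclic opening of the oxazolidinone. The fallback sets out from 10 and changes from hydride cleavage to hydrolysis followed by borane reduction. LiOH/H2O2 (THF/H2O, 0 °C) gives (R)-4-tert-butoxy-2-[4-(tert-butyldimethylsilyloxy)-3-methoxybenzyl]-4-oxobutanoic acid F1, with auxiliary 5 recovered. BH3·SMe2 (THF, 0 °C → rt) then reduces the free acid chemoselectively in the presence of the tert-butyl ester and comes back to the route at 11.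

## Further compounds

F1 | step 5 | (R)-4-tert-butoxy-2-[4-(tert-butyldimethylsilyloxy)-3-methoxybenzyl]-4-oxobutanoic acid | COc1cc(C[C@H](CC(=O)OC(C)(C)C)C(=O)O)ccc1O[Si](C)(C)C(C)(C)C
F2 | step 8 | methyl 4-(tert-butyldimethylsilyloxy)-3,5-dimethoxybenzoate | COC(=O)c1cc(OC)c(O[Si](C)(C)C(C)(C)C)c(OC)c1
F3 | step 8 | (3S,4R)-3-[4-(tert-butyldimethylsilyloxy)-3,5-dimethoxybenzoyl]-4-[4-(tert-butyldimethylsilyloxy)-3-methoxybenzyl]dihydrofuran-2(3H)-one | COc1cc(C[C@H]2COC(=O)[C@@H]2C(=O)c2cc(OC)c(O[Si](C)(C)C(C)(C)C)c(OC)c2)ccc1O[Si](C)(C)C(C)(C)C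
F4 | step 10 | (3Z,4R)-3-[4-(tert-butyldimethylsilyloxy)-3,5-dimethoxybenzylidene]-4-[4-(tert-butyldimethylsilyloxy)-3-methoxybenzyl]dihydrofuran-2(3H)-one | COc1cc(C[C@H]2COC(=O)/C2=C\c2cc(OC)c(O[Si](C)(C)C(C)(C)C)c(OC)c2)ccc1O[Si](C)(C)C(C)(C)C
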